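The readings were computed with made-up constants; noise was put on by code.

Slowness is what you inherit with this flask. In the zeta run the over-reaction product reads 9 % at 12.0 min and 12 % at 20.0 min, so we expect this flask to be still moving when you come.

all flasks: electrophile 0.050 M (in portions, 3)

| charge | free base | protonated nucleophile | remark | time |
|---|---|---|---|---|
| theta | 0.075 M | 0.050 M | run made earlier; portions every 2.5 min |  |
| zeta | 0.11 M | 0.050 M | run made earlier; portions every 2.5 min |  |
| flask | 0.150 M | 0.0500 M | the portions of electrophile follow each other after 2.5 min, the first at the start | 20 min |

| run | time / min | electrophile / % | target / % | over-reaction product / % |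
|---|---|---|---|---|
| theta | 1.00 | 28 | 2 | 3 |
| theta | 3.00 | 46 | 6 | 0 |
| theta | 6.00 | 57 | 11 | 1 |
| theta | 8.00 | 43 | 18 | 2 |
| theta | 12.0 | 32 | 21 | 5 |
| theta | 15.0 | 29 | 21 | 0 |
| theta | 20.0 | 24 | 27 | 5 |
| zeta | 1.50 | 23 | 3 | 0 |
| zeta | 2.50 | 18 | 5 | 0 |
| zeta | 4.00 | 41 | 6 | 2 |
| zeta | 6.00 | 61 | 9 | 1 |
| zeta | 8.00 | 45 | 17 | 4 |
| zeta | 12.0 | 31 | 19 | 9 |
| zeta | 20.0 | 25 | 21 | 12 |

(readings scatter by 1.5 percentage points)

- at 20 min, what has stopped the reaction, if anything has (the free base has run out first / forward and back rates have come level / it is still moving / all of the electrophile has reacted)
- conversion of electrophile at 20 min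
- amount of target at 20 min, in percent of the electrophile charged
- amount of over-reaction product at 20 min, in percent of the electrophile charged

- the numbers in the tables scatter with a standard deviation of 1.5 percentage points
- steps thought possible: electrophile + nucleophile -> acid set free + target; nucleophile + acid set free <-> protonated nucleophile; acid set free + free base <-> salt of the base; acid set free -> by-product carried off; free base + target -> over-reaction product; electrophile <-> dormant form
- what has gone from electrophile into another species counts as reacted, even if it can come back
- the reaction counts as stopped when no species that holds the electrophile changes by six tenths of a point or more over the second half of the time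

We take it that the free base must first take the acid off the protonated nucleophile, so we count the spare base: [free base] less [protonated nucleophile] as charged. That is 0.0250 M in the theta run, 0.0600 M in the zeta run and 0.100 M in this flask. From theta to zeta the final over-reaction reading rises by a factor of 2.40, and the spare base by 2.40, while the charge of free base rises by 1.47.

So we carry a factor: the ratio of over-reaction product to target at 20.0 min, with the portions as in the runs, per unit of spare base, read in the zeta run as 9.52 L mol⁻¹. This flask has more spare base than the zeta run, and the factor gives it a ratio of 0.952. Taking target plus over-reaction product as in the zeta run, 33.0 %, we reckon target 16.9 % and over-reaction product 16.1 %. Please add no free base, since that raises the spare base.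

The forecast says it is still moving, with conversion 77 %, target 22 % and over-reaction product 16 %, seeing in target plus over-reaction product “a weak base dependence”. Its target stands above ours.

The flask gives: it is still moving, conversion 75.3 %, target 15.0 %, over-reaction product 20.4 %.

    electrophile + nucleophile → acid set free + target (k = 1.33 L mol⁻¹ min⁻¹)
    nucleophile + acid set free ⇌ protonated nucleophile, settled at all times (K = 1210 L mol⁻¹)
    acid set free + free base ⇌ salt of the base, settled at all times (K = 16300 L mol⁻¹)
    acid set free → by-product carried off (k = 0.0404 min⁻¹)
    free base + target → over-reaction product (k = 1.02 L mol⁻¹ min⁻¹)
    electrophile ⇌ dormant form (K = 1.42, k = 0.172 min⁻¹)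

This flask stood at a ratio of 1.36 at 20.0 min, above the 0.952 we reckoned, and its target lies below both our figure and the forecast's. The neighbouring flask charged with 0.12 M of protonated nucleophile has 0.0300 M of spare base as charged, so the same factor gives it a ratio of 0.286. That neighbour held target 41.5 % and over-reaction product 16.3 % at 20.0 min, a ratio of 0.393.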